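## Structural features

The target is a heliangolide-type germacranolide: a ten-membered carbocycle (C1–C10) trans-fused along C6–C7 to an α-methylene-γ-butyrolactone (O6, C12, C11, exocyclic C13). The ring carries a Z-trisubstituted C4=C5 alkene with a hydroxymethyl group (C15) on C4, a secondary allylic alcohol at C3 (3S), and a trans-epoxide across C1–C10 (1R,10R) whose C10 bears the C14 methyl. C6 (R), C7 (R) and C8 (R) form a contiguous triad, with the C8 angelate on the face cis to C11; C3 and the epoxide carbons are isolated from the triad and from each other. Fragile elements are the exocyclic enoate (Michael acceptor), the angelate (Z to E drift under acyl activation or base), the doubly allylic C6–O bond, and the tertiary epoxide, which lies transannular to the 3-hydroxyl. The real difficulty is the closure of a strained ten-membered ring holding one Z and one E trisubstituted alkene, together with control of the C6–C7–C8 triad. The key step exploits the homoallylic alcohol pattern C13=C11–C7–C8–O8: with the butenolide ring (O6–C6–C7=C11–C12) already present, an allylmetal at C13 attacks a C8 aldehyde through C7, which closes the carbocycle, moves the double bond to C11=C13 and leaves the lactone on O6.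

## Logic of the disconnections

36 ⇒ 35 ⇒ 34. The two O–Si bonds and then the C1–O and C10–O bonds are cut. The free hydroxyls and the epoxide are the most fragile functions and are therefore the last to appear. This reduces the target to a protected triene. The forward steps demand a peracid that selects C1=C10 among four alkenes and attacks its outer face, and a desilylation that spares the epoxide.

34 ⇒ 31 + 32. The C8–O acyl bond is cut, with inversion at C8. The angelate is isomerisation-prone and belongs late, and the ring closure is expected to deliver the 8α alcohol. The stereochemical correction thus costs no extra step. The forward step demands a clean SN2 displacement at a secondary carbinol flanked by allylic hydrogens.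

31 ⇒ 29. The C7–C8 ring bond is cut. This one cut removes the ring, two stereocentres and the exocyclic alkene, and leaves an open chain with only C3 and C6 as stereocentres. The forward step demands γ-attack of the allylmetal, ring closure in preference to oligomerisation, and neutral conditions for a β,γ-unsaturated aldehyde.

29 ⇒ 28 ⇒ 27 ⇒ 26 ⇒ 25. These are functional-group changes at C8 (aldehyde, alcohol, ether) and C13 (bromide, alcohol, silyl ether). Both reactive termini are unmasked as late as possible, the bromide before the aldehyde because the bromination reagent would attack an aldehyde. The demand is three mutually orthogonal oxygen protections.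

25 ⇒ 24 ⇒ 22. The C12–O6 and C11–C12 bonds are cut (C12 arrives as CO), then C11–I and C7–H across an alkyne. The lactone carbonyl is the simplest one-carbon unit to add, and the alkyne stores the C7=C11 geometry. The demand is hydride delivery to C7 directed by O6, anti addition, and a base mild enough for the new butenolide.

22 ⇒ 18 + 20. The C6–C7 bond is cut. This sets C6 by catalyst control and attaches C7, C11 and C13 in one piece. The demand is enantioface control at a β,β-disubstituted enal with a remote stereocentre.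

18 ⇒ 16 ⇒ 15 ⇒ 14 ⇒ 13 ⇒ 11 + 6. After oxidation-state changes at C6 and C3, the C3–C4 bond is cut. This separates the Z-alkene unit from the E-alkene unit at the carbinol carbon and gives two achiral fragments. The demand is a base-free coupling of an alkenyl iodide with an enolisable aldehyde, with C3 then set by a reagent-controlled reduction.

11 ⇒ 10 ⇒ 8 ⇒ 7. The C4–I and C5–H bonds across the alkyne and two O–Si bonds are cut. Anti addition places iodine, and later C3, cis to C6. The demand is regioselective hydroalumination directed by the one free hydroxyl.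

6 ⇒ 5 ⇒ 2 ⇒ 1. The C1–C2 and C10–C14 bonds are cut. Syn carbometalation of a terminal alkyne fixes the E geometry of C1=C10. The demand is regioselective methylalumination and epoxide opening by the alkenylalanate with retention.

20 ⇒ 19. One O–Si bond is cut; the demand is trivial.

## Other disconnections considered

Alternative 1: The cut is at O6–C12 and C11–C12 of the angelate A1, which is the same substance as 34. The forward step is a cyclocarbonylation of the 7-ethynyl cyclodecadien-6-ol A2 with divalent palladium (PdCl2(PPh3)2, SnCl2, CO). In its favour, the Michael acceptor is made last and is exposed to no other step, O8 is already acylated so no lactone regiochemistry arises, and the endgame from A1 is identical; on these points it is the equal of the chosen plan, and better for the lifetime of the enoate. Against it, the step forms no ring carbon–carbon bond. A2 already contains the ten-membered ring and the C6–C7–C8 triad, so the hard ring closure is only moved to an earlier, undefined step. The doubly allylic C6 hydroxyl of A2 can ionise under the acidic tin and palladium chlorides, and palladium hydrides can move the alkenes. Step 20 builds the ring, the C7–C8 bond, two stereocentres and the methylene at once, so the chosen plan is shorter and mechanistically tighter.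

Alternative 2: The cut is at C4=C5 of the acetonide A3. The forward step is ring-closing metathesis of the seco-diene A4 (vinyl on C6, methylene on the dioxane) with the second-generation Grubbs catalyst. In its favour, all stereocentres are set before ring closure by an intermolecular allylation, where the C8 configuration can be steered by the choice of metal; this is better than the chosen plan. The Z geometry is the one a ten-membered ring prefers, and convergence is equal. Against it, a trisubstituted alkene from a 1,1-disubstituted partner in a ten-membered ring is among the hardest metathesis closures. The alkylidene on C5 can instead engage C1=C10 and close a six-membered ring with loss of the C1–C4 segment, and the lactone methylene is a further competitor. The acetonide needs acid for removal, which must then precede epoxidation. Step counts are similar; the chosen plan is safer at the ring closure.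

Alternative 3: The cut is at C1=C10 and C6=O of the cyclodecadienone A5. The forward step is a Wharton–Grob fragmentation of the hydroazulene diol monomesylate A6 with KOtBu. In its favour, the ring comes from a fused bicycle without high dilution, the E alkene follows stereospecifically from the anti-periplanar C6–C10 and C1–O bonds, and the seven-membered ring guarantees Z-C4=C5; for ring formation it is better than the chosen plan. Against it, A5 has no C11–C13 unit, C7 is a methylene and C6 a ketone. The lactone must be grafted by regioselective C7 alkylation, C6 reduction, lactonisation and methylenation, at least five steps with two new stereocentres to control. The C8 ether is β to the new ketone and can be lost by E1cB under the alkoxide base, and A6 needs a quaternary C10. The chosen plan is clearly better in step economy and in control of C6 and C7.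

Key step: step 20

Remarks on the chemistry (assumptions):
- Germacrane numbering (C1–C15, O6 for the lactone oxygen) is used for all open-chain and cyclic compounds.
- In the closed chair of step 20 the 7,8-anti adduct is expected, so the cyclisation product is drawn as the 8α (8S) alcohol and the angelate is introduced with inversion.
- In step 13 Si-face delivery with the (S,S) ligand is assumed; both antipodes are commercial, and the other is used if the first run shows the opposite sense.

## Steps

Step 1
Reactants: 1 but-3-yn-1-ol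
Product: 2 1-[(but-3-yn-1-yloxy)methyl]-4-methoxybenzene
Conditions: NaH, PMBCl, Bu4NI (cat.), THF/DMF, 0 °C → rt
Reagents that add atoms: 4-methoxybenzyl chloride, COc1ccc(CCl)cc1
Why: Williamson etherification; only the hydroxyl is deprotonated by NaH, and the PMB ether is orthogonal to all silyl ethers used later.

Step 2
Reactants: 2 1-[(but-3-yn-1-yloxy)methyl]-4-methoxybenzene
Product: 5 (E)-6-[(4-methoxybenzyl)oxy]-4-methylhex-3-en-1-ol, via alkenyldimethylalane 3 (not isolated), via lithium alkenylalanate 4 (not isolated)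
Conditions: Me3Al, Cp2ZrCl2 (20 mol %), CH2Cl2, 0 °C → rt; n-BuLi, hexane/THF, −78 → 0 °C; ethylene oxide, 0 °C
Reagents that add atoms: trimethylaluminium, C[Al](C)C; ethylene oxide, C1CO1
Why: Negishi zirconium-catalysed carboalumination adds methyl (to C10) and aluminium (to C1) syn across the terminal alkyne, which fixes the E geometry; the alanate opens ethylene oxide with retention and adds C2 and C3.

Step 3
Reactants: 5 (E)-6-[(4-methoxybenzyl)oxy]-4-methylhex-3-en-1-ol
Product: 6 (E)-6-[(4-methoxybenzyl)oxy]-4-methylhex-3-enal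
Conditions: DMP, NaHCO3, CH2Cl2, 0 °C; used crude
Reagents that add atoms: none
Why: Dess–Martin oxidation under bicarbonate buffer is neutral, so the β,γ-double bond should not move into conjugation.

Step 4
Reactants: 7 but-2-yne-1,4-diol
Product: 8 4-[(tert-butyldimethylsilyl)oxy]but-2-yn-1-ol
Conditions: NaH (1 equiv), TBSCl (1 equiv), THF, 0 °C → rt, diol in excess
Reagents that add atoms: tert-butyldimethylsilyl chloride, CC(C)(C)[Si](C)(C)Cl
Why: Monosilylation of a symmetrical diol through its mono-alkoxide; the oxygen silylated here becomes O15 and keeps its TBS group to the last step.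

Step 5
Reactants: 8 4-[(tert-butyldimethylsilyl)oxy]but-2-yn-1-ol
Product: 10 (Z)-4-[(tert-butyldimethylsilyl)oxy]-3-iodobut-2-en-1-ol, via cyclic alkenylalanate 9 (not isolated)
Conditions: NaAlH2(OCH2CH2OMe)2, THF, 0 °C → rt; I2, THF, −78 °C
Reagents that add atoms: iodine, II
Why: Hydroxyl-directed trans-hydroalumination delivers hydride to C5 and aluminium to C4 in a five-membered alanate; iodinolysis with retention puts iodine cis to C6, the place C3 must later take for the Z-C4=C5 alkene.

Step 6
Reactants: 10 (Z)-4-[(tert-butyldimethylsilyl)oxy]-3-iodobut-2-en-1-ol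
Product: 11 (Z)-1-[(tert-butyldimethylsilyl)oxy]-2-iodo-4-[(triethylsilyl)oxy]but-2-ene
Conditions: TESCl, imidazole, CH2Cl2, 0 °C
Reagents that add atoms: chlorotriethylsilane, CC[Si](Cl)(CC)CC
Why: Silylation of the primary alcohol; the TES ether on O6 is the one group that step 11 later converts directly into the aldehyde.

Step 7
Reactants: 11 (Z)-1-[(tert-butyldimethylsilyl)oxy]-2-iodo-4-[(triethylsilyl)oxy]but-2-ene; 6 (E)-6-[(4-methoxybenzyl)oxy]-4-methylhex-3-enal
Product: 13 (2Z,6E)-3-{[(tert-butyldimethylsilyl)oxy]methyl}-9-[(4-methoxybenzyl)oxy]-7-methyl-1-[(triethylsilyl)oxy]nona-2,6-dien-4-ol (racemic at C3), via alkenylchromium dichloride 12 (not isolated)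
Conditions: CrCl2 (4 equiv), NiCl2 (1 mol %), DMSO, rt
Reagents that add atoms: none
Why: Nozaki–Hiyama–Kishi coupling forms C3–C4 with retention of the alkene geometry; no basic reagent is present, so the enolisable β,γ-unsaturated aldehyde should survive; C3 is formed racemic and is corrected in steps 8 and 9.

Step 8
Reactants: 13 (2Z,6E)-3-{[(tert-butyldimethylsilyl)oxy]methyl}-9-[(4-methoxybenzyl)oxy]-7-methyl-1-[(triethylsilyl)oxy]nona-2,6-dien-4-ol
Product: 14 (2Z,6E)-3-{[(tert-butyldimethylsilyl)oxy]methyl}-9-[(4-methoxybenzyl)oxy]-7-methyl-1-[(triethylsilyl)oxy]nona-2,6-dien-4-one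
Conditions: DMP, NaHCO3, CH2Cl2, 0 °C; used crude
Reagents that add atoms: none
Why: Dess–Martin oxidation of the allylic alcohol to the enone under buffered conditions, which should leave the doubly activated C2 methylene untouched.

Step 9
Reactants: 14 (2Z,6E)-3-{[(tert-butyldimethylsilyl)oxy]methyl}-9-[(4-methoxybenzyl)oxy]-7-methyl-1-[(triethylsilyl)oxy]nona-2,6-dien-4-one
Product: 15 (2Z,4S,6E)-3-{[(tert-butyldimethylsilyl)oxy]methyl}-9-[(4-methoxybenzyl)oxy]-7-methyl-1-[(triethylsilyl)oxy]nona-2,6-dien-4-ol
Conditions: (R)-Me-CBS (20 mol %), catecholborane, PhMe, −78 °C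
Reagents that add atoms: none
Why: Corey–Bakshi–Shibata reduction; the α-branched alkenyl group acts as the large substituent and the allylic methylene as the small one, so the (R)-oxazaborolidine should give the 3S carbinol, and catecholborane at low temperature does not hydroborate the alkenes.

Step 10
Reactants: 15 (2Z,4S,6E)-3-{[(tert-butyldimethylsilyl)oxy]methyl}-9-[(4-methoxybenzyl)oxy]-7-methyl-1-[(triethylsilyl)oxy]nona-2,6-dien-4-ol
Product: 16 (2Z,4S,6E)-4-[(tert-butyldimethylsilyl)oxy]-3-{[(tert-butyldimethylsilyl)oxy]methyl}-9-[(4-methoxybenzyl)oxy]-7-methyl-1-[(triethylsilyl)oxy]nona-2,6-diene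
Conditions: TBSOTf, 2,6-lutidine, CH2Cl2, −78 °C
Reagents that add atoms: tert-butyldimethylsilyl triflate, CC(C)(C)[Si](C)(C)OS(=O)(=O)C(F)(F)F
Why: Silylation of the hindered secondary allylic alcohol with the silyl triflate; the configuration at C3 is not touched.

Step 11
Reactants: 16 (2Z,4S,6E)-4-[(tert-butyldimethylsilyl)oxy]-3-{[(tert-butyldimethylsilyl)oxy]methyl}-9-[(4-methoxybenzyl)oxy]-7-methyl-1-[(triethylsilyl)oxy]nona-2,6-diene
Product: 18 (2Z,4S,6E)-4-[(tert-butyldimethylsilyl)oxy]-3-{[(tert-butyldimethylsilyl)oxy]methyl}-9-[(4-methoxybenzyl)oxy]-7-methylnona-2,6-dienal, via alkoxydimethylsulfonium chloride 17 (not isolated)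
Conditions: (COCl)2, DMSO, CH2Cl2, −78 → −40 °C; Et3N, −78 → 0 °C
Reagents that add atoms: none
Why: Swern oxidation applied directly to a primary triethylsilyl ether: the activated sulfoxide cleaves the unhindered O–SiEt3 bond and the alkoxysulfonium salt collapses to the enal, while the secondary and the hindered primary TBS ethers react far more slowly.

Step 12
Reactants: 19 prop-2-yn-1-ol
Product: 20 triethyl(prop-2-yn-1-yloxy)silane
Conditions: TESCl, imidazole, CH2Cl2, 0 °C
Reagents that add atoms: chlorotriethylsilane, CC[Si](Cl)(CC)CC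
Why: Routine silylation; the TES ether on the future O13 can later be removed in the presence of both TBS ethers.

Step 13
Reactants: 18 (2Z,4S,6E)-4-[(tert-butyldimethylsilyl)oxy]-3-{[(tert-butyldimethylsilyl)oxy]methyl}-9-[(4-methoxybenzyl)oxy]-7-methylnona-2,6-dienal; 20 triethyl(prop-2-yn-1-yloxy)silane
Product: 22 (4R,5Z,7S,9E)-7-[(tert-butyldimethylsilyl)oxy]-6-{[(tert-butyldimethylsilyl)oxy]methyl}-12-[(4-methoxybenzyl)oxy]-10-methyl-1-[(triethylsilyl)oxy]dodeca-5,9-dien-2-yn-4-ol, via methyl(alkynyl)zinc 21 (not isolated)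
Conditions: Me2Zn, (S,S)-ProPhenol (20 mol %), Ph3PO (40 mol %), PhMe, 0 °C → rt
Reagents that add atoms: none
Why: Zinc–ProPhenol-catalysed asymmetric alkynylation, a reaction type for which enals are good substrates; the dinuclear zinc catalyst binds the alkynylzinc and the aldehyde and should deliver the alkyne to the Si face (6R), the remote 3S centre being too far away to interfere.

Step 14
Reactants: 22 (4R,5Z,7S,9E)-7-[(tert-butyldimethylsilyl)oxy]-6-{[(tert-butyldimethylsilyl)oxy]methyl}-12-[(4-methoxybenzyl)oxy]-10-methyl-1-[(triethylsilyl)oxy]dodeca-5,9-dien-2-yn-4-ol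
Product: 24 (2Z,4R,5Z,7S,9E)-7-[(tert-butyldimethylsilyl)oxy]-6-{[(tert-butyldimethylsilyl)oxy]methyl}-2-iodo-12-[(4-methoxybenzyl)oxy]-10-methyl-1-[(triethylsilyl)oxy]dodeca-2,5,9-trien-4-ol, via cyclic alkenylalanate 23 (not isolated)
Conditions: NaAlH2(OCH2CH2OMe)2, THF, −20 → 0 °C; I2, THF, −78 °C
Reagents that add atoms: iodine, II
Why: Trans-hydroalumination directed by the C6 alkoxide (the same reaction type as step 5): hydride goes to C7 and aluminium to C11, and iodinolysis with retention places iodine on C11 cis to the C6 carbinol, as lactonisation requires.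

Step 15
Reactants: 24 (2Z,4R,5Z,7S,9E)-7-[(tert-butyldimethylsilyl)oxy]-6-{[(tert-butyldimethylsilyl)oxy]methyl}-2-iodo-12-[(4-methoxybenzyl)oxy]-10-methyl-1-[(triethylsilyl)oxy]dodeca-2,5,9-trien-4-ol
Product: 25 (5R)-5-[(1Z,3S,5E)-3-[(tert-butyldimethylsilyl)oxy]-2-{[(tert-butyldimethylsilyl)oxy]methyl}-8-[(4-methoxybenzyl)oxy]-6-methylocta-1,5-dien-1-yl]-3-{[(triethylsilyl)oxy]methyl}furan-2(5H)-one
Conditions: PdCl2(PPh3)2 (5 mol %), CO (1 atm), K2CO3, THF, rt
Reagents that add atoms: carbon monoxide, [C-]#[O+]
Why: Palladium-catalysed carbonylative lactonisation of a (Z)-3-iodoallylic alcohol: oxidative addition into C11–I, CO insertion and capture of the acylpalladium by the cis hydroxyl give the butenolide with C13 already attached to C11; C6 is not a reacting centre.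

Step 16
Reactants: 25 (5R)-5-[(1Z,3S,5E)-3-[(tert-butyldimethylsilyl)oxy]-2-{[(tert-butyldimethylsilyl)oxy]methyl}-8-[(4-methoxybenzyl)oxy]-6-methylocta-1,5-dien-1-yl]-3-{[(triethylsilyl)oxy]methyl}furan-2(5H)-one
Product: 26 (5R)-5-[(1Z,3S,5E)-3-[(tert-butyldimethylsilyl)oxy]-2-{[(tert-butyldimethylsilyl)oxy]methyl}-8-[(4-methoxybenzyl)oxy]-6-methylocta-1,5-dien-1-yl]-3-(hydroxymethyl)furan-2(5H)-one
Conditions: PPTS (cat.), MeOH/CH2Cl2, 0 °C
Reagents that add atoms: none
Why: Acid-catalysed methanolysis of a primary triethylsilyl ether is much faster than that of the TBS ethers, and the mildly acidic medium does not endanger the C6 centre.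

Step 17
Reactants: 26 (5R)-5-[(1Z,3S,5E)-3-[(tert-butyldimethylsilyl)oxy]-2-{[(tert-butyldimethylsilyl)oxy]methyl}-8-[(4-methoxybenzyl)oxy]-6-methylocta-1,5-dien-1-yl]-3-(hydroxymethyl)furan-2(5H)-one
Product: 27 (5R)-3-(bromomethyl)-5-[(1Z,3S,5E)-3-[(tert-butyldimethylsilyl)oxy]-2-{[(tert-butyldimethylsilyl)oxy]methyl}-8-[(4-methoxybenzyl)oxy]-6-methylocta-1,5-dien-1-yl]furan-2(5H)-one
Conditions: CBr4, PPh3, CH2Cl2, −20 → 0 °C
Reagents that add atoms: tetrabromomethane, BrC(Br)(Br)Br
Why: Appel bromination of the primary allylic alcohol under neutral conditions; it is placed before the aldehyde is unveiled because this reagent pair would olefinate an aldehyde.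

Step 18
Reactants: 27 (5R)-3-(bromomethyl)-5-[(1Z,3S,5E)-3-[(tert-butyldimethylsilyl)oxy]-2-{[(tert-butyldimethylsilyl)oxy]methyl}-8-[(4-methoxybenzyl)oxy]-6-methylocta-1,5-dien-1-yl]furan-2(5H)-one
Product: 28 (5R)-3-(bromomethyl)-5-[(1Z,3S,5E)-3-[(tert-butyldimethylsilyl)oxy]-2-{[(tert-butyldimethylsilyl)oxy]methyl}-8-hydroxy-6-methylocta-1,5-dien-1-yl]furan-2(5H)-one
Conditions: DDQ, CH2Cl2/pH 7 buffer, 0 °C
Reagents that add atoms: none
Why: Oxidative cleavage of the PMB ether in buffered, neutral medium, which the allylic bromide, the butenolide and the silyl ethers should tolerate.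

Step 19
Reactants: 28 (5R)-3-(bromomethyl)-5-[(1Z,3S,5E)-3-[(tert-butyldimethylsilyl)oxy]-2-{[(tert-butyldimethylsilyl)oxy]methyl}-8-hydroxy-6-methylocta-1,5-dien-1-yl]furan-2(5H)-one
Product: 29 (3E,6S,7Z)-8-[(2R)-4-(bromomethyl)-5-oxo-2,5-dihydrofuran-2-yl]-6-[(tert-butyldimethylsilyl)oxy]-7-{[(tert-butyldimethylsilyl)oxy]methyl}-3-methylocta-3,7-dienal
Conditions: DMP, NaHCO3, CH2Cl2, 0 °C; used at once
Reagents that add atoms: none
Why: Dess–Martin oxidation of the primary alcohol without base; the β,γ-unsaturated C8 aldehyde is not purified on silica but carried directly into the ring closure.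

Step 20
Reactants: 29 (3E,6S,7Z)-8-[(2R)-4-(bromomethyl)-5-oxo-2,5-dihydrofuran-2-yl]-6-[(tert-butyldimethylsilyl)oxy]-7-{[(tert-butyldimethylsilyl)oxy]methyl}-3-methylocta-3,7-dienal
Product: 31 (3S,6R,7R,8S,4Z,1(10)E)-3,15-bis[(tert-butyldimethylsilyl)oxy]-8-hydroxygermacra-1(10),4,11(13)-trien-12,6-olide (8α-alcohol), via allylchromium dichloride 30 (not isolated)
Conditions: CrCl2 (10 equiv), THF, rt, syringe-pump addition of 29, final 0.002 M
Reagents that add atoms: none
Why: Two equivalents of divalent chromium reduce the allylic C13–Br bond to the allylchromium 30, which adds to the tethered C8 aldehyde through its γ-carbon C7 in a closed six-membered Zimmerman–Traxler chair (Cr, O8, C8, C7, C11, C13). The closest known reaction type is the Nozaki–Hiyama allylation of aldehydes with 3-(bromomethyl)furan-2(5H)-ones, together with its intramolecular use for medium and large carbocycles. The ten-membered ring closes in the 10-exo-trig mode and the double bond moves to the exocyclic C11=C13 position. C7 is controlled by the resident C6 centre: the chain that carries the aldehyde leaves C6 through C5, and the new bond should form on the butenolide face opposite to C5, which gives the trans-fused lactone (7R). C8 is controlled by the chair: C6 is an E-type γ-substituent locked by the lactone ring and sits pseudo-equatorial, C9 takes the pseudo-equatorial place, H7 and H8 are trans-diaxial, and the 7,8-anti adduct (8S, 8α-OH) should result; the same arrangement places O8 next to C13, as in the usual fold of the germacranolide ring. The step needs γ- and not α-attack, which the chair and the smaller ring secure, and ring closure in preference to oligomerisation, which slow addition into excess CrCl2 at high dilution secures. Divalent chromium leaves the aldehyde, the lactone, the silyl ethers and the isolated alkenes alone, and the neutral medium protects the β,γ-unsaturated aldehyde and the base-sensitive C6–H.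

Step 21
Reactants: 31 (3S,6R,7R,8S,4Z,1(10)E)-3,15-bis[(tert-butyldimethylsilyl)oxy]-8-hydroxygermacra-1(10),4,11(13)-trien-12,6-olide; 32 angelic acid [(Z)-2-methylbut-2-enoic acid]
Product: 34 (3S,6R,7R,8R,4Z,1(10)E)-3,15-bis[(tert-butyldimethylsilyl)oxy]-8-[(Z)-2-methylbut-2-enoyloxy]germacra-1(10),4,11(13)-trien-12,6-olide, via alkoxyphosphonium angelate 33 (not isolated)
Conditions: PPh3, DIAD, PhMe, 0 °C → rt
Reagents that add atoms: none
Why: Mitsunobu esterification: angelate displaces the alkoxyphosphonium group by SN2 and inverts C8 from 8S to 8R; the acid reacts as a nucleophile and is never activated as an acyl electrophile, which avoids the usual route of Z to E isomerisation to the tiglate.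

Step 22
Reactants: 34 (3S,6R,7R,8R,4Z,1(10)E)-3,15-bis[(tert-butyldimethylsilyl)oxy]-8-[(Z)-2-methylbut-2-enoyloxy]germacra-1(10),4,11(13)-trien-12,6-olide
Product: 35 (1R,3S,6R,7R,8R,10R,4Z)-3,15-bis[(tert-butyldimethylsilyl)oxy]-1,10-epoxy-8-[(Z)-2-methylbut-2-enoyloxy]germacra-4,11(13)-dien-12,6-olide
Conditions: mCPBA, NaHCO3, CH2Cl2, −20 → 0 °C
Reagents that add atoms: 3-chloroperoxybenzoic acid, OOC(=O)c1cccc(Cl)c1
Why: Prilezhaev epoxidation: C1=C10 is the only electron-rich alkene (C4=C5 carries three allylic oxygens, the other two are conjugated with carbonyls), and in the preferred ring fold with C14 on the β-face only the outer face of this E alkene is open, which should give the 1β,10α (1R,10R) trans-epoxide.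

Step 23
Reactants: 35 (1R,3S,6R,7R,8R,10R,4Z)-3,15-bis[(tert-butyldimethylsilyl)oxy]-1,10-epoxy-8-[(Z)-2-methylbut-2-enoyloxy]germacra-4,11(13)-dien-12,6-olide
Product: 36 (1R,3S,6R,7R,8R,10R,4Z)-1,10-epoxy-3,15-dihydroxy-8-[(Z)-2-methylbut-2-enoyloxy]germacra-4,11(13)-dien-12,6-olide (CNP0187917.1)
Conditions: HF·pyridine, pyridine, THF, 0 °C
Reagents that add atoms: none
Why: Fluoride-mediated desilylation of both TBS ethers, buffered with excess pyridine so that the medium is neither acidic enough to open the tertiary epoxide nor basic enough to trigger conjugate addition or angelate isomerisation.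

## Compound list

1 | but-3-yn-1-ol | C#CCCO | starting material
2 | 1-[(but-3-yn-1-yloxy)methyl]-4-methoxybenzene | C#CCCOCc1ccc(OC)cc1 | intermediate
3 | (E)-{4-[(4-methoxybenzyl)oxy]-2-methylbut-1-en-1-yl}dimethylalane | C[Al](C)/C=C(\C)CCOCc1ccc(OC)cc1 | intermediate (not isolated)
4 | lithium butyl{(E)-4-[(4-methoxybenzyl)oxy]-2-methylbut-1-en-1-yl}dimethylalanate | [Li+].CCCC[Al-](C)(C)/C=C(\C)CCOCc1ccc(OC)cc1 | intermediate (not isolated)
5 | (E)-6-[(4-methoxybenzyl)oxy]-4-methylhex-3-en-1-ol | OCC/C=C(\C)CCOCc1ccc(OC)cc1 | intermediate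
6 | (E)-6-[(4-methoxybenzyl)oxy]-4-methylhex-3-enal | O=CC/C=C(\C)CCOCc1ccc(OC)cc1 | intermediate
7 | but-2-yne-1,4-diol | OCC#CCO | starting material
8 | 4-[(tert-butyldimethylsilyl)oxy]but-2-yn-1-ol | OCC#CCO[Si](C)(C)C(C)(C)C | intermediate
9 | sodium 3-{[(tert-butyldimethylsilyl)oxy]methyl}-2,2-bis(2-methoxyethoxy)-2,5-dihydro-1,2-oxaluminol-2-uide | [Na+].COCCO[Al-]1(OCCOC)OCC=C1CO[Si](C)(C)C(C)(C)C | intermediate (not isolated)
10 | (Z)-4-[(tert-butyldimethylsilyl)oxy]-3-iodobut-2-en-1-ol | OC/C=C(\I)CO[Si](C)(C)C(C)(C)C | intermediate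
11 | (Z)-1-[(tert-butyldimethylsilyl)oxy]-2-iodo-4-[(triethylsilyl)oxy]but-2-ene | CC[Si](CC)(CC)OC/C=C(\I)CO[Si](C)(C)C(C)(C)C | intermediate
12 | dichloro{(Z)-1-[(tert-butyldimethylsilyl)oxy]-4-[(triethylsilyl)oxy]but-2-en-2-yl}chromium (trivalent chromium) | CC[Si](CC)(CC)OC/C=C(\[Cr](Cl)Cl)CO[Si](C)(C)C(C)(C)C | intermediate (not isolated)
13 | (2Z,6E)-3-{[(tert-butyldimethylsilyl)oxy]methyl}-9-[(4-methoxybenzyl)oxy]-7-methyl-1-[(triethylsilyl)oxy]nona-2,6-dien-4-ol, racemic at C3 | CC[Si](CC)(CC)OC/C=C(/CO[Si](C)(C)C(C)(C)C)C(O)C/C=C(\C)CCOCc1ccc(OC)cc1 | intermediate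
14 | (2Z,6E)-3-{[(tert-butyldimethylsilyl)oxy]methyl}-9-[(4-methoxybenzyl)oxy]-7-methyl-1-[(triethylsilyl)oxy]nona-2,6-dien-4-one | CC[Si](CC)(CC)OC/C=C(/CO[Si](C)(C)C(C)(C)C)C(=O)C/C=C(\C)CCOCc1ccc(OC)cc1 | intermediate
15 | (2Z,4S,6E)-3-{[(tert-butyldimethylsilyl)oxy]methyl}-9-[(4-methoxybenzyl)oxy]-7-methyl-1-[(triethylsilyl)oxy]nona-2,6-dien-4-ol | CC[Si](CC)(CC)OC/C=C(/CO[Si](C)(C)C(C)(C)C)[C@@H](O)C/C=C(\C)CCOCc1ccc(OC)cc1 | intermediate
16 | (2Z,4S,6E)-4-[(tert-butyldimethylsilyl)oxy]-3-{[(tert-butyldimethylsilyl)oxy]methyl}-9-[(4-methoxybenzyl)oxy]-7-methyl-1-[(triethylsilyl)oxy]nona-2,6-diene | CC[Si](CC)(CC)OC/C=C(/CO[Si](C)(C)C(C)(C)C)[C@@H](O[Si](C)(C)C(C)(C)C)C/C=C(\C)CCOCc1ccc(OC)cc1 | intermediate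
17 | alkoxydimethylsulfonium chloride of the C6 oxygen of 16 | [Cl-].C[S+](C)OC/C=C(/CO[Si](C)(C)C(C)(C)C)[C@@H](O[Si](C)(C)C(C)(C)C)C/C=C(\C)CCOCc1ccc(OC)cc1 | intermediate (not isolated)
18 | (2Z,4S,6E)-4-[(tert-butyldimethylsilyl)oxy]-3-{[(tert-butyldimethylsilyl)oxy]methyl}-9-[(4-methoxybenzyl)oxy]-7-methylnona-2,6-dienal | O=C/C=C(/CO[Si](C)(C)C(C)(C)C)[C@@H](O[Si](C)(C)C(C)(C)C)C/C=C(\C)CCOCc1ccc(OC)cc1 | intermediate
19 | prop-2-yn-1-ol | C#CCO | starting material
20 | triethyl(prop-2-yn-1-yloxy)silane | C#CCO[Si](CC)(CC)CC | intermediate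
21 | methyl{3-[(triethylsilyl)oxy]prop-1-yn-1-yl}zinc | C[Zn]C#CCO[Si](CC)(CC)CC | intermediate (not isolated)
22 | (4R,5Z,7S,9E)-7-[(tert-butyldimethylsilyl)oxy]-6-{[(tert-butyldimethylsilyl)oxy]methyl}-12-[(4-methoxybenzyl)oxy]-10-methyl-1-[(triethylsilyl)oxy]dodeca-5,9-dien-2-yn-4-ol | CC[Si](CC)(CC)OCC#C[C@H](O)/C=C(/CO[Si](C)(C)C(C)(C)C)[C@@H](O[Si](C)(C)C(C)(C)C)C/C=C(\C)CCOCc1ccc(OC)cc1 | intermediate
23 | sodium alanate of 22: 2,2-bis(2-methoxyethoxy)-2,5-dihydro-1,2-oxaluminol-2-uide with O6 and C11 on aluminium, (5R) | [Na+].COCCO[Al-]1(OCCOC)O[C@H](/C=C(/CO[Si](C)(C)C(C)(C)C)[C@@H](O[Si](C)(C)C(C)(C)C)C/C=C(\C)CCOCc2ccc(OC)cc2)C=C1CO[Si](CC)(CC)CC | intermediate (not isolated)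
24 | (2Z,4R,5Z,7S,9E)-7-[(tert-butyldimethylsilyl)oxy]-6-{[(tert-butyldimethylsilyl)oxy]methyl}-2-iodo-12-[(4-methoxybenzyl)oxy]-10-methyl-1-[(triethylsilyl)oxy]dodeca-2,5,9-trien-4-ol | CC[Si](CC)(CC)OC/C(I)=C/[C@H](O)/C=C(/CO[Si](C)(C)C(C)(C)C)[C@@H](O[Si](C)(C)C(C)(C)C)C/C=C(\C)CCOCc1ccc(OC)cc1 | intermediate
25 | (5R)-5-[(1Z,3S,5E)-3-[(tert-butyldimethylsilyl)oxy]-2-{[(tert-butyldimethylsilyl)oxy]methyl}-8-[(4-methoxybenzyl)oxy]-6-methylocta-1,5-dien-1-yl]-3-{[(triethylsilyl)oxy]methyl}furan-2(5H)-one | CC[Si](CC)(CC)OCC1=C[C@H](OC1=O)/C=C(/CO[Si](C)(C)C(C)(C)C)[C@@H](O[Si](C)(C)C(C)(C)C)C/C=C(\C)CCOCc1ccc(OC)cc1 | intermediate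
26 | 3-(hydroxymethyl) analogue of 25 | OCC1=C[C@H](OC1=O)/C=C(/CO[Si](C)(C)C(C)(C)C)[C@@H](O[Si](C)(C)C(C)(C)C)C/C=C(\C)CCOCc1ccc(OC)cc1 | intermediate
27 | 3-(bromomethyl) analogue of 25 | BrCC1=C[C@H](OC1=O)/C=C(/CO[Si](C)(C)C(C)(C)C)[C@@H](O[Si](C)(C)C(C)(C)C)C/C=C(\C)CCOCc1ccc(OC)cc1 | intermediate
28 | (5R)-3-(bromomethyl)-5-[(1Z,3S,5E)-3-[(tert-butyldimethylsilyl)oxy]-2-{[(tert-butyldimethylsilyl)oxy]methyl}-8-hydroxy-6-methylocta-1,5-dien-1-yl]furan-2(5H)-one | BrCC1=C[C@H](OC1=O)/C=C(/CO[Si](C)(C)C(C)(C)C)[C@@H](O[Si](C)(C)C(C)(C)C)C/C=C(\C)CCO | intermediate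
29 | (3E,6S,7Z)-8-[(2R)-4-(bromomethyl)-5-oxo-2,5-dihydrofuran-2-yl]-6-[(tert-butyldimethylsilyl)oxy]-7-{[(tert-butyldimethylsilyl)oxy]methyl}-3-methylocta-3,7-dienal | BrCC1=C[C@H](OC1=O)/C=C(/CO[Si](C)(C)C(C)(C)C)[C@@H](O[Si](C)(C)C(C)(C)C)C/C=C(\C)CC=O | intermediate
30 | allylchromium dichloride from 29 (trivalent chromium on C13) | Cl[Cr](Cl)CC1=C[C@H](OC1=O)/C=C(/CO[Si](C)(C)C(C)(C)C)[C@@H](O[Si](C)(C)C(C)(C)C)C/C=C(\C)CC=O | intermediate (not isolated)
31 | (3S,6R,7R,8S,4Z,1(10)E)-3,15-bis[(tert-butyldimethylsilyl)oxy]-8-hydroxygermacra-1(10),4,11(13)-trien-12,6-olide (8α-OH) | C=C1C(=O)O[C@@H]2/C=C(/CO[Si](C)(C)C(C)(C)C)[C@@H](O[Si](C)(C)C(C)(C)C)C/C=C(\C)C[C@H](O)[C@@H]12 | intermediate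
32 | angelic acid, (Z)-2-methylbut-2-enoic acid | C/C=C(/C)C(=O)O | starting material
33 | 8-O-triphenylphosphonium derivative of 31, angelate salt | C=C1C(=O)O[C@@H]2/C=C(/CO[Si](C)(C)C(C)(C)C)[C@@H](O[Si](C)(C)C(C)(C)C)C/C=C(\C)C[C@H](O[P+](c3ccccc3)(c3ccccc3)c3ccccc3)[C@@H]12.C/C=C(/C)C(=O)[O-] | intermediate (not isolated)
34 | (3S,6R,7R,8R,4Z,1(10)E)-3,15-bis[(tert-butyldimethylsilyl)oxy]-8-[(Z)-2-methylbut-2-enoyloxy]germacra-1(10),4,11(13)-trien-12,6-olide (8β-angelate) | C=C1C(=O)O[C@@H]2/C=C(/CO[Si](C)(C)C(C)(C)C)[C@@H](O[Si](C)(C)C(C)(C)C)C/C=C(\C)C[C@@H](OC(=O)/C(C)=C\C)[C@@H]12 | intermediate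
35 | (1R,3S,6R,7R,8R,10R,4Z)-3,15-bis[(tert-butyldimethylsilyl)oxy]-1,10-epoxy-8-[(Z)-2-methylbut-2-enoyloxy]germacra-4,11(13)-dien-12,6-olide | C=C1C(=O)O[C@@H]2/C=C(/CO[Si](C)(C)C(C)(C)C)[C@@H](O[Si](C)(C)C(C)(C)C)C[C@H]3O[C@]3(C)C[C@@H](OC(=O)/C(C)=C\C)[C@@H]12 | intermediate
36 | (1R,3S,6R,7R,8R,10R,4Z)-1,10-epoxy-3,15-dihydroxy-8-[(Z)-2-methylbut-2-enoyloxy]germacra-4,11(13)-dien-12,6-olide (CNP0187917.1) | C=C1C(=O)O[C@@H]2/C=C(/CO)[C@@H](O)C[C@H]3O[C@]3(C)C[C@@H](OC(=O)/C(C)=C\C)[C@@H]12 | target

## Step count and least certain steps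

Total step count: 23. Longest linear sequence: 19 steps (from 7 through steps 4–11 and 13–23; the chain from 1 through steps 1–3, 7–11 and 13–23 is equally long).

Step 20 (key step). The most likely failure is intermolecular coupling to dimers and oligomers, because closing a ten-membered ring is entropically and enthalpically costly; protonation of the allylchromium would give simple reduction. Attack on the other butenolide face, or a switch of the chair, would change C7 or C8. Fallback, setting out from 28: the bromide is exchanged for tin with hexabutylditin and catalytic Pd(PPh3)4 (zerovalent palladium) in THF to give the allylstannane alcohol F1. Dess–Martin oxidation gives the stannyl aldehyde F2, which is cyclised with BF3·OEt2 in CH2Cl2 at −78 °C under high dilution. This Lewis-acid route passes through an open transition state, which needs no metal bridge between O8 and C13 and has an intrinsic preference for the 7,8-syn adduct, the 8β-alcohol F3. F3 is esterified with retention by the Yamaguchi method (32, 2,4,6-trichlorobenzoyl chloride, Et3N, then toluene, 80 °C) through the mixed anhydride F4. The fallback rejoins the route at 34; if the 8α-alcohol forms instead, it rejoins at 31.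

Step 21. The most likely failure is E2 loss of the activated C8 oxygen, because allylic hydrogens sit on both neighbours (C7 and C9); a hindered carbinol can also react through an acyloxyphosphonium path with retention. Fallback, setting out from 31: the alcohol is converted with chloromethanesulfonyl chloride and pyridine into the chloromethanesulfonate F5. F5 is displaced with cesium angelate (from 32 and Cs2CO3) and 18-crown-6 in toluene, an SN2 inversion with a more reactive leaving group and a naked carboxylate. The fallback rejoins the route at 34.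

Step 15. The most likely failure is base-induced removal of the C6 hydrogen once the butenolide exists, since it is γ to the lactone carbonyl and allylic to C4=C5; this would racemise C6 or shift the double bonds. Fallback, setting out from 24: the iodide is treated with t-BuLi (3 equiv) in THF/Et2O at −78 °C to give the alkoxide–alkenyllithium, which is carboxylated with CO2. Acidification with cold aqueous HCl to pH 3 gives the (Z)-hydroxy acid F6, which lactonises without any base in contact with the butenolide. The fallback rejoins the route at 25.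

Step 22. The most likely failure is poor facial selectivity: attack on a minor ring fold with C14 on the α-face would give the 1α,10β-epoxide, and a slow reaction would allow competing oxidation at C4=C5. Fallback, setting out from 34: a Shi epoxidation (fructose-derived ketone of the enantiomeric series chosen by the spiro transition-state model for 1R,10R, KHSO5, buffered MeCN/dimethoxymethane/water, 0 °C) replaces substrate control by reagent control on this E-trisubstituted alkene. It rejoins the route at 35 and makes no new compound.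

Step 23. The most likely failure is transannular opening of the tertiary epoxide at C10 by the freed 3-hydroxyl, or its opening by fluoride under acid catalysis. Fallback, setting out from 34: the order of the last two steps is reversed. Desilylation with HF·pyridine/pyridine gives the triene diol F7, in which no epoxide is yet present. Epoxidation with mCPBA (NaHCO3, CH2Cl2, −20 °C) then relies on the much higher reactivity of C1=C10 compared with the oxygen-deactivated C4=C5. The fallback ends at 36.

## Further compounds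

F1 | step 20 | (5R)-5-[(1Z,3S,5E)-3-[(tert-butyldimethylsilyl)oxy]-2-{[(tert-butyldimethylsilyl)oxy]methyl}-8-hydroxy-6-methylocta-1,5-dien-1-yl]-3-[(tributylstannyl)methyl]furan-2(5H)-one | CCCC[Sn](CCCC)(CCCC)CC1=C[C@H](OC1=O)/C=C(/CO[Si](C)(C)C(C)(C)C)[C@@H](O[Si](C)(C)C(C)(C)C)C/C=C(\C)CCO
F2 | step 20 | (3E,6S,7Z)-6-[(tert-butyldimethylsilyl)oxy]-7-{[(tert-butyldimethylsilyl)oxy]methyl}-3-methyl-8-{(2R)-5-oxo-4-[(tributylstannyl)methyl]-2,5-dihydrofuran-2-yl}octa-3,7-dienal | CCCC[Sn](CCCC)(CCCC)CC1=C[C@H](OC1=O)/C=C(/CO[Si](C)(C)C(C)(C)C)[C@@H](O[Si](C)(C)C(C)(C)C)C/C=C(\C)CC=O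
F3 | step 20 | (3S,6R,7R,8R,4Z,1(10)E)-3,15-bis[(tert-butyldimethylsilyl)oxy]-8-hydroxygermacra-1(10),4,11(13)-trien-12,6-olide (8β-OH) | C=C1C(=O)O[C@@H]2/C=C(/CO[Si](C)(C)C(C)(C)C)[C@@H](O[Si](C)(C)C(C)(C)C)C/C=C(\C)C[C@@H](O)[C@@H]12
F4 | step 20 | (Z)-2-methylbut-2-enoic 2,4,6-trichlorobenzoic anhydride | C/C=C(/C)C(=O)OC(=O)c1c(Cl)cc(Cl)cc1Cl
F5 | step 21 | 8-O-(chloromethanesulfonyl) derivative of 31 (8S) | C=C1C(=O)O[C@@H]2/C=C(/CO[Si](C)(C)C(C)(C)C)[C@@H](O[Si](C)(C)C(C)(C)C)C/C=C(\C)C[C@H](OS(=O)(=O)CCl)[C@@H]12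
F6 | step 15 | (2Z,4R,5Z,7S,9E)-7-[(tert-butyldimethylsilyl)oxy]-6-{[(tert-butyldimethylsilyl)oxy]methyl}-4-hydroxy-12-[(4-methoxybenzyl)oxy]-10-methyl-2-{[(triethylsilyl)oxy]methyl}dodeca-2,5,9-trienoic acid | CC[Si](CC)(CC)OC/C(C(=O)O)=C/[C@H](O)/C=C(/CO[Si](C)(C)C(C)(C)C)[C@@H](O[Si](C)(C)C(C)(C)C)C/C=C(\C)CCOCc1ccc(OC)cc1
F0 | step 22 | none | none
F7 | step 23 | (3S,6R,7R,8R,4Z,1(10)E)-3,15-dihydroxy-8-[(Z)-2-methylbut-2-enoyloxy]germacra-1(10),4,11(13)-trien-12,6-olide | C=C1C(=O)O[C@@H]2/C=C(/CO)[C@@H](O)C/C=C(\C)C[C@@H](OC(=O)/C(C)=C\C)[C@@H]12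
A1 | alternative 1 | (4Z,1(10)E)-germacradienolide 8β-angelate bis-TBS ether (same substance as 34) | C=C1C(=O)O[C@@H]2/C=C(/CO[Si](C)(C)C(C)(C)C)[C@@H](O[Si](C)(C)C(C)(C)C)C/C=C(\C)C[C@@H](OC(=O)/C(C)=C\C)[C@@H]12
A2 | alternative 1 | 7-ethynyl-6-hydroxycyclodeca-1(10),4-diene 8-angelate bis-TBS ether | O[C@@H]1/C=C(/CO[Si](C)(C)C(C)(C)C)[C@@H](O[Si](C)(C)C(C)(C)C)C/C=C(\C)C[C@@H](OC(=O)/C(C)=C\C)[C@H]1C#C
A3 | alternative 2 | 3,15-acetonide of the 1(10)-alkene analogue of the target | C=C1C(=O)O[C@@H]2/C=C3/COC(C)(C)O[C@H]3C/C=C(\C)C[C@@H](OC(=O)/C(C)=C\C)[C@@H]12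
A4 | alternative 2 | seco-diene: 5-vinyl α-methylene lactone with 8-angelate, E-C1=C10 chain and 5-methylene-1,3-dioxane | C=C1C(=O)O[C@H](C=C)[C@H]1[C@H](OC(=O)/C(C)=C\C)C/C(C)=C/C[C@@H]1OC(C)(C)OCC1=C
A5 | alternative 3 | (4Z,1(10)E)-cyclodecadien-6-one with C8 PMB ether and 3,15-bis-TBS ethers | O=C1/C=C(/CO[Si](C)(C)C(C)(C)C)[C@@H](O[Si](C)(C)C(C)(C)C)C/C=C(\C)C[C@@H](OCc2ccc(OC)cc2)C1
A6 | alternative 3 | cis-fused bicyclo[5.3.0]dec-4-ene: C6 tertiary alcohol, C1 mesylate anti to the C6–C10 bond, C10 methyl, C8 PMB ether | C[C@]12C[C@@H](OCc3ccc(OC)cc3)C[C@@]1(O)/C=C(/CO[Si](C)(C)C(C)(C)C)[C@@H](O[Si](C)(C)C(C)(C)C)C[C@@H]2OS(C)(=O)=O
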